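The route rests on cutting the eremophilane core at C5–C10 and C3–C4, so that both carbocycles come from one open chain. An intramolecular Diels–Alder reaction between an (E)-β-methyl enoate (C15 ester, C4=C5) and a (1E,3E)-1-silyloxy diene (C10=C1–C2=C3) closes ring A and ring B in a single operation and sets C3, C4, C5 and C10. It exploits the fact that these four contiguous stereocentres, including quaternary C5 and the cis carbon substituents on C4 and C5, all lie on ring A. The precursor is an undeca-2,8,10-trienoate whose C6–C9 tether carries the C7 isopropenyl group and an 8,9-cis-acetonide, with C8 and C9 drawn from 2-deoxy-D-ribose.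

Key step: step 8

Remarks on the chemistry:
- Eremophilane numbering is kept for all intermediates (C14 = methyl on C5, C15 = carbon on C4, C11–C13 = isopropenyl); β is the face of C14 and α the opposite face.
- The cycloaddition precursor needs 8R,9S, which is the 2-deoxy-D-erythro pattern. A glyceraldehyde acetonide used as the C8–C10 unit with its aldehyde carbon as C8 would have to be the S enantiomer. 2-Deoxy-D-ribose is used instead and supplies C1, C10, C9, C8 and C7 with both centres correct.
- Counted through the ester carbon the triene is an undeca-2,8,10-trienoate (a 1,7,9-decatriene when counted from C4).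
- (S)-Pent-1-yn-3-ol and angelic acid are taken as commercial.

Step 1
Reactants: 1 2-deoxy-D-ribose; 2 2-methoxypropene
Product: 3 2-deoxy-3,4-O-isopropylidene-D-erythro-pentopyranose (lactol; anomer mixture)
Conditions: PPTS (cat.), EtOAc, 0 °C to rt
Reagents that add atoms: 2-methoxypropene, C=C(C)OC
Why: Acid-catalysed acetonide formation (transketalisation with the enol ether) engages the only cis-vicinal diol of the pyranose form, O3/O4, and leaves the anomeric hydroxyl free; no stereocentre is created.

Step 2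
Reactants: 3 lactol acetonide; 4 (1,3-dioxolan-2-ylmethyl)triphenylphosphonium bromide
Product: 5 [(4R,5S)-5-[3-(1,3-dioxolan-2-yl)prop-2-en-1-yl]-2,2-dimethyl-1,3-dioxolan-4-yl]methanol (C1=C2 as Z/E mixture)
Conditions: KOtBu, THF, 0 °C to rt
Reagents that add atoms: (1,3-dioxolan-2-ylmethyl)triphenylphosphonium bromide, [Br-].C(C1OCCO1)[P+](c1ccccc1)(c1ccccc1)c1ccccc1
Why: Wittig olefination of the open-chain aldehyde in equilibrium with the lactol adds C2 and C3 as a masked enal and frees the C7 hydroxyl; the alkene geometry is unimportant because C1–C2 becomes the central single bond of the diene in step 7.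

Step 3
Reactants: 5 alkenyl dioxolane alcohol; 6 1-(triphenylphosphoranylidene)propan-2-one
Product: 8 (3E)-4-[(4R,5S)-5-[3-(1,3-dioxolan-2-yl)prop-2-en-1-yl]-2,2-dimethyl-1,3-dioxolan-4-yl]but-3-en-2-one, via aldehyde 7 (not isolated)
Conditions: Dess–Martin periodinane, CH2Cl2, 0 °C to rt; then 6, 40 °C
Reagents that add atoms: 1-(triphenylphosphoranylidene)propan-2-one, CC(=O)C=P(c1ccccc1)(c1ccccc1)c1ccccc1
Why: Dess–Martin oxidation gives the α-alkoxy aldehyde, which is trapped at once by the non-basic keto-stabilised ylide (Wittig reaction) to give the E-enone, so that C8 should not epimerise.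

Step 4
Reactants: 8 enone; 9 isopropenylmagnesium bromide
Product: 11 (4S)-4-[(4R,5S)-5-[3-(1,3-dioxolan-2-yl)prop-2-en-1-yl]-2,2-dimethyl-1,3-dioxolan-4-yl]-5-methylhex-5-en-2-one, via trimethylsilyl enol ether 10 (not isolated)
Conditions: CuI (20 mol %), Me3SiCl, THF, −78 °C; then K2CO3 (cat.), MeOH, 0 °C
Reagents that add atoms: isopropenylmagnesium bromide, C=C(C)[Mg]Br
Why: Copper-catalysed, silyl chloride-accelerated conjugate addition of the alkenyl Grignard reagent to the γ-alkoxy (E)-enone should occur anti to the C8–O bond (modified Felkin–Anh arrangement with H8 inside), which sets C7 as S with isopropenyl and O8 anti, the usual sense for organocopper additions to γ-alkoxy enones and enoates.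

Step 5
Reactants: 11 methyl ketone; 12 trimethyl phosphonoacetate
Product: 13 methyl (2E,5S)-5-[(4R,5S)-5-[3-(1,3-dioxolan-2-yl)prop-2-en-1-yl]-2,2-dimethyl-1,3-dioxolan-4-yl]-3,6-dimethylhepta-2,6-dienoate
Conditions: NaH, THF, 0 to 50 °C
Reagents that add atoms: trimethyl phosphonoacetate, COC(=O)CP(=O)(OC)OC
Why: Horner–Wadsworth–Emmons olefination of the methyl ketone places the ester trans to the larger C6 branch and should give mainly the (E)-β-methyl enoate, the minor Z isomer being removed by chromatography.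

Step 6
Reactants: 13 enoate acetal; 14 water
Product: 15 methyl (2E,5S)-5-[(4R,5S)-2,2-dimethyl-5-[(2E)-4-oxobut-2-en-1-yl]-1,3-dioxolan-4-yl]-3,6-dimethylhepta-2,6-dienoate
Conditions: PPTS (cat.), acetone/H2O (10:1), 50 °C
Reagents that add atoms: water, O
Why: Mild acid-catalysed acetal hydrolysis cleaves the allylic dioxolane through its alkenyl-stabilised oxocarbenium ion, while the acetone medium keeps the 8,9-acetonide in place and the acid equilibrates the enal to E.

Step 7
Reactants: 15 enal; 16 tert-butyldimethylsilyl trifluoromethanesulfonate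
Product: 17 methyl (2E,5S)-5-[(4R,5S)-5-[(1E,3E)-4-(tert-butyldimethylsilyloxy)buta-1,3-dien-1-yl]-2,2-dimethyl-1,3-dioxolan-4-yl]-3,6-dimethylhepta-2,6-dienoate
Conditions: Et3N, CH2Cl2, −78 to 0 °C
Reagents that add atoms: tert-butyldimethylsilyl trifluoromethanesulfonate, CC(C)(C)[Si](C)(C)OS(=O)(=O)C(F)(F)F
Why: Soft enolisation (O-silylation of the enal, then γ-deprotonation at C10 by the amine) gives the silyl dienol ether without a free dienolate that could expel O9; the s-trans enal should give E at C2=C3 and allylic strain should favour E at C10=C1.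

Step 8
Reactants: 17 silyloxy trienoate
Product: 18 methyl 3β-(tert-butyldimethylsilyloxy)-8α,9α-isopropylidenedioxy-10αH-eremophila-1,11-dien-15-oate (trans-fused; 4β-CO2Me; 5β-CH3; 7α-isopropenyl)
Conditions: toluene (0.01 M), BHT (cat.), Et3N (trace), 150 °C, sealed tube
Reagents that add atoms: none
Why: A concerted, suprafacial thermal [4+2] cycloaddition (HOMO of the 1-silyloxy diene C10=C1–C2=C3 with LUMO of the enoate C4=C5, the oxygenated terminus C3 pairing with ester-bearing C4) forms C5–C10 and C3–C4; the closest known reaction type is the thermal type 1 intramolecular Diels–Alder reaction of ester-terminated undeca-2,8,10-trienoates to trans-fused octalins. Ring A closes as the new cyclohexene through both new bonds, while ring B closes through the C5–C10 bond alone across the four-carbon tether C6–C9, which adopts a chair held gauche by the cis-dioxolane. C4 and C5 take the cis relation of C15 and C14 from the E-enoate geometry, and C3 and C10 take the cis relation of H3 and H10 from the (1E,3E)-diene geometry. The ester-endo, tether-anti transition state, favoured by secondary overlap of the ester carbonyl with C1–C2, puts O3 cis to C15 and makes the ring fusion trans (C14 anti to H10). The π-faces are chosen by C7, C8 and C9: one chair has isopropenyl and O9 equatorial with O8 axial, whereas the other trans-fused chair would hold isopropenyl, O9 and C14 all syn-axial. The step therefore needs endo over exo selectivity, which rests on the ester activation, and one tether chair over the other, which rests on the 7S,8R,9S pattern; BHT and a trace of base protect the acid-labile dienol ether.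

Step 9
Reactants: 18 cycloadduct ester
Product: 19 3β-(tert-butyldimethylsilyloxy)-8α,9α-isopropylidenedioxy-10αH-eremophila-1,11-dien-15-ol
Conditions: LiAlH4, Et2O, 0 °C
Reagents that add atoms: none
Why: Hydride reduction of the ester gives the primary alcohol, while the silyl ether, the acetonide and both alkenes are inert to LiAlH4.

Step 10
Reactants: 19 primary alcohol; 20 4-methylbenzenesulfonyl chloride
Product: 21 3β-(tert-butyldimethylsilyloxy)-8α,9α-isopropylidenedioxy-10αH-eremophila-1,11-dien-15-yl 4-methylbenzenesulfonate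
Conditions: Et3N, DMAP (cat.), CH2Cl2, 0 °C to rt
Reagents that add atoms: 4-methylbenzenesulfonyl chloride, Cc1ccc(cc1)S(=O)(=O)Cl
Why: Sulfonylation of the only free hydroxyl turns C15–O into a leaving group without touching any stereocentre.

Step 11
Reactants: 21 tosylate
Product: 22 3β-(tert-butyldimethylsilyloxy)-8α,9α-isopropylidenedioxy-10αH-eremophila-1,11-diene (4β-CH3)
Conditions: LiBHEt3, THF, 0 to 60 °C
Reagents that add atoms: none
Why: SN2 displacement of the primary tosylate by the strongly nucleophilic hydride of LiBHEt3 turns C15 into the C4 methyl group, this reagent attacking carbon and not sulfur even at β-branched primary centres.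

Step 12
Reactants: 22 silyl ether
Product: 23 8α,9α-isopropylidenedioxy-10αH-eremophila-1,11-dien-3β-ol
Conditions: Bu4NF, THF, rt
Reagents that add atoms: none
Why: Fluoride-mediated desilylation frees the axial allylic 3β-alcohol and leaves the acetonide untouched.

Step 13
Reactants: 23 allylic alcohol
Product: 24 8α,9α-isopropylidenedioxy-10αH-eremophila-1,11-dien-3-one
Conditions: Dess–Martin periodinane, CH2Cl2, 0 °C to rt
Reagents that add atoms: none
Why: Dess–Martin oxidation under neutral conditions gives the enone without base that could epimerise C4 or deconjugate toward C10.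

Step 14
Reactants: 24 enone
Product: 26 8α,9α-isopropylidenedioxy-10αH-eremophil-11-en-3α-ol, via saturated ketone 25 (not isolated)
Conditions: Li, NH3(l)/THF, −78 °C; then EtOH, −33 °C; NH4Cl
Reagents that add atoms: none
Why: Dissolving-metal (Birch-type) reduction first saturates the conjugated C1=C2 bond while the isolated isopropenyl group is inert, and after ethanol releases the ketone it is reduced under thermodynamic control to the equatorial 3α-alcohol, the axial epimer being disfavoured by the syn-axial C14 methyl.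

Step 15
Reactants: 27 (S)-pent-1-yn-3-ol; 28 angelic acid
Product: 29 (R)-pent-1-yn-3-yl (Z)-2-methylbut-2-enoate
Conditions: PPh3, i-PrO2C–N=N–CO2i-Pr (DIAD), THF, 0 °C to rt
Reagents that add atoms: angelic acid, C/C=C(/C)C(=O)O
Why: Mitsunobu esterification inverts the propargylic carbinol centre (S to R) by SN2 attack of the carboxylate and, since the acid is never activated at its carbonyl, the angelate should keep its Z geometry.

Step 16
Reactants: 29 propargylic angelate; 30 carbon dioxide
Product: 31 (4R)-4-[(Z)-2-methylbut-2-enoyloxy]hex-2-ynoic acid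
Conditions: LiN(SiMe3)2, THF, −78 °C; CO2; then aq. HCl
Reagents that add atoms: carbon dioxide, O=C=O
Why: Deprotonation of the terminal alkyne by the non-nucleophilic amide and carboxylation with CO2 gives the ynoic acid; the angelate has no α-hydrogen and should not be attacked at −78 °C.

Step 17
Reactants: 26 3α-alcohol; 31 ynoic acid
Product: 32 8α,9α-isopropylidenedioxy-10αH-eremophil-11-en-3α-yl (4R)-4-[(Z)-2-methylbut-2-enoyloxy]hex-2-ynoate
Conditions: i-PrN=C=N-i-Pr, DMAP (cat.), CH2Cl2, −20 to 0 °C
Reagents that add atoms: (4R)-4-[(Z)-2-methylbut-2-enoyloxy]hex-2-ynoic acid, OC(=O)C#C[C@@H](CC)OC(=O)/C(C)=C\C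
Why: Carbodiimide (Steglich) esterification acylates the equatorial C3 alcohol with retention, and carrying the side chain as the alkyne avoids the Z to E isomerisation that activating a (Z)-enoic acid risks.

Step 18
Reactants: 32 ynoate
Product: 33 8α,9α-isopropylidenedioxy-10αH-eremophil-11-en-3α-yl (2Z,4R)-4-[(Z)-2-methylbut-2-enoyloxy]hex-2-enoate
Conditions: H2 (1 atm), Pd/CaCO3 poisoned with Pb(OAc)2 (Lindlar catalyst), quinoline, EtOAc, rt
Reagents that add atoms: none
Why: Lindlar semi-hydrogenation adds hydrogen syn to the electron-poor alkyne to give the Z-enoate, and the poisoned catalyst should spare the isopropenyl and angelate alkenes.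

Step 19
Reactants: 33 acetonide
Product: 34 8α,9α-dihydroxy-10αH-eremophil-11-en-3α-yl (2Z,4R)-4-[(Z)-2-methylbut-2-enoyloxy]hex-2-enoate (3R,4R,5R,7S,8R,9S,10R; CNP0382739.1)
Conditions: AcOH/H2O (4:1), 40 °C
Reagents that add atoms: none
Why: Mild aqueous-acid hydrolysis of the isopropylidene acetal frees the 8,9-diol under conditions that the two esters, the Z-enoate and the isopropenyl group should tolerate.

Compound list
1 | 2-deoxy-D-ribose, (3S,4R)-3,4,5-trihydroxypentanal (open-chain form) | O=CC[C@H](O)[C@H](O)CO | starting material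
2 | 2-methoxypropene | C=C(C)OC | starting material
3 | 2-deoxy-3,4-O-isopropylidene-D-erythro-pentopyranose (anomer mixture) | OC1C[C@@H]2OC(C)(C)O[C@@H]2CO1 | intermediate
4 | (1,3-dioxolan-2-ylmethyl)triphenylphosphonium bromide | [Br-].C(C1OCCO1)[P+](c1ccccc1)(c1ccccc1)c1ccccc1 | starting material
5 | [(4R,5S)-5-[3-(1,3-dioxolan-2-yl)prop-2-en-1-yl]-2,2-dimethyl-1,3-dioxolan-4-yl]methanol (C1=C2 Z/E mixture) | OC[C@H]1OC(C)(C)O[C@H]1CC=CC2OCCO2 | intermediate
6 | 1-(triphenylphosphoranylidene)propan-2-one | CC(=O)C=P(c1ccccc1)(c1ccccc1)c1ccccc1 | starting material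
7 | (4S,5S)-5-[3-(1,3-dioxolan-2-yl)prop-2-en-1-yl]-2,2-dimethyl-1,3-dioxolane-4-carbaldehyde | O=C[C@H]1OC(C)(C)O[C@H]1CC=CC2OCCO2 | intermediate (not isolated)
8 | (3E)-4-[(4R,5S)-5-[3-(1,3-dioxolan-2-yl)prop-2-en-1-yl]-2,2-dimethyl-1,3-dioxolan-4-yl]but-3-en-2-one | CC(=O)/C=C/[C@H]1OC(C)(C)O[C@H]1CC=CC2OCCO2 | intermediate
9 | isopropenylmagnesium bromide | C=C(C)[Mg]Br | starting material
10 | trimethylsilyl enol ether of 11 (C5=C6 enol ether, geometry not defined) | CC(O[Si](C)(C)C)=C[C@@H](C(C)=C)[C@H]1OC(C)(C)O[C@H]1CC=CC2OCCO2 | intermediate (not isolated)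
11 | (4S)-4-[(4R,5S)-5-[3-(1,3-dioxolan-2-yl)prop-2-en-1-yl]-2,2-dimethyl-1,3-dioxolan-4-yl]-5-methylhex-5-en-2-one | CC(=O)C[C@@H](C(C)=C)[C@H]1OC(C)(C)O[C@H]1CC=CC2OCCO2 | intermediate
12 | trimethyl phosphonoacetate | COC(=O)CP(=O)(OC)OC | starting material
13 | methyl (2E,5S)-5-[(4R,5S)-5-[3-(1,3-dioxolan-2-yl)prop-2-en-1-yl]-2,2-dimethyl-1,3-dioxolan-4-yl]-3,6-dimethylhepta-2,6-dienoate | COC(=O)/C=C(\C)C[C@@H](C(C)=C)[C@H]1OC(C)(C)O[C@H]1CC=CC2OCCO2 | intermediate
14 | water | O | starting material
15 | methyl (2E,5S)-5-[(4R,5S)-2,2-dimethyl-5-[(2E)-4-oxobut-2-en-1-yl]-1,3-dioxolan-4-yl]-3,6-dimethylhepta-2,6-dienoate | COC(=O)/C=C(\C)C[C@@H](C(C)=C)[C@H]1OC(C)(C)O[C@H]1C/C=C/C=O | intermediate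
16 | tert-butyldimethylsilyl trifluoromethanesulfonate | CC(C)(C)[Si](C)(C)OS(=O)(=O)C(F)(F)F | starting material
17 | methyl (2E,5S)-5-[(4R,5S)-5-[(1E,3E)-4-(tert-butyldimethylsilyloxy)buta-1,3-dien-1-yl]-2,2-dimethyl-1,3-dioxolan-4-yl]-3,6-dimethylhepta-2,6-dienoate | COC(=O)/C=C(\C)C[C@@H](C(C)=C)[C@H]1OC(C)(C)O[C@H]1/C=C/C=C/O[Si](C)(C)C(C)(C)C | intermediate
18 | methyl 3β-(tert-butyldimethylsilyloxy)-8α,9α-isopropylidenedioxy-10αH-eremophila-1,11-dien-15-oate (trans-fused) | C=C(C)[C@@H]1C[C@]2(C)[C@@H](C(=O)OC)[C@@H](O[Si](C)(C)C(C)(C)C)C=C[C@H]2[C@H](OC(C)(C)O3)[C@@H]13 | intermediate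
19 | 3β-(tert-butyldimethylsilyloxy)-8α,9α-isopropylidenedioxy-10αH-eremophila-1,11-dien-15-ol | C=C(C)[C@@H]1C[C@]2(C)[C@@H](CO)[C@@H](O[Si](C)(C)C(C)(C)C)C=C[C@H]2[C@H](OC(C)(C)O3)[C@@H]13 | intermediate
20 | 4-methylbenzenesulfonyl chloride | Cc1ccc(cc1)S(=O)(=O)Cl | starting material
21 | 15-O-tosylate of 19 | C=C(C)[C@@H]1C[C@]2(C)[C@@H](COS(=O)(=O)c4ccc(C)cc4)[C@@H](O[Si](C)(C)C(C)(C)C)C=C[C@H]2[C@H](OC(C)(C)O3)[C@@H]13 | intermediate
22 | 3β-(tert-butyldimethylsilyloxy)-8α,9α-isopropylidenedioxy-10αH-eremophila-1,11-diene | C=C(C)[C@@H]1C[C@]2(C)[C@@H](C)[C@@H](O[Si](C)(C)C(C)(C)C)C=C[C@H]2[C@H](OC(C)(C)O3)[C@@H]13 | intermediate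
23 | 8α,9α-isopropylidenedioxy-10αH-eremophila-1,11-dien-3β-ol | C=C(C)[C@@H]1C[C@]2(C)[C@@H](C)[C@@H](O)C=C[C@H]2[C@H](OC(C)(C)O3)[C@@H]13 | intermediate
24 | 8α,9α-isopropylidenedioxy-10αH-eremophila-1,11-dien-3-one | C=C(C)[C@@H]1C[C@]2(C)[C@@H](C)C(=O)C=C[C@H]2[C@H](OC(C)(C)O3)[C@@H]13 | intermediate
25 | 8α,9α-isopropylidenedioxy-10αH-eremophil-11-en-3-one | C=C(C)[C@@H]1C[C@]2(C)[C@@H](C)C(=O)CC[C@H]2[C@H](OC(C)(C)O3)[C@@H]13 | intermediate (not isolated)
26 | 8α,9α-isopropylidenedioxy-10αH-eremophil-11-en-3α-ol | C=C(C)[C@@H]1C[C@]2(C)[C@@H](C)[C@H](O)CC[C@H]2[C@H](OC(C)(C)O3)[C@@H]13 | intermediate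
27 | (S)-pent-1-yn-3-ol | C#C[C@@H](O)CC | starting material
28 | angelic acid, (Z)-2-methylbut-2-enoic acid | C/C=C(/C)C(=O)O | starting material
29 | (R)-pent-1-yn-3-yl (Z)-2-methylbut-2-enoate | C#C[C@@H](CC)OC(=O)/C(C)=C\C | intermediate
30 | carbon dioxide | O=C=O | starting material
31 | (4R)-4-[(Z)-2-methylbut-2-enoyloxy]hex-2-ynoic acid | OC(=O)C#C[C@@H](CC)OC(=O)/C(C)=C\C | intermediate
32 | 8α,9α-isopropylidenedioxy-10αH-eremophil-11-en-3α-yl (4R)-4-[(Z)-2-methylbut-2-enoyloxy]hex-2-ynoate | C=C(C)[C@@H]1C[C@]2(C)[C@@H](C)[C@H](OC(=O)C#C[C@@H](CC)OC(=O)/C(C)=C\C)CC[C@H]2[C@H](OC(C)(C)O3)[C@@H]13 | intermediate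
33 | 8α,9α-isopropylidenedioxy-10αH-eremophil-11-en-3α-yl (2Z,4R)-4-[(Z)-2-methylbut-2-enoyloxy]hex-2-enoate | C=C(C)[C@@H]1C[C@]2(C)[C@@H](C)[C@H](OC(=O)/C=C\[C@@H](CC)OC(=O)/C(C)=C\C)CC[C@H]2[C@H](OC(C)(C)O3)[C@@H]13 | intermediate
34 | CNP0382739.1, (3R,4R,5R,7S,8R,9S,10R)-8,9-dihydroxyeremophil-11-en-3-yl (2Z,4R)-4-[(Z)-2-methylbut-2-enoyloxy]hex-2-enoate | C=C(C)[C@@H]1C[C@]2(C)[C@@H](C)[C@H](OC(=O)/C=C\[C@@H](CC)OC(=O)/C(C)=C\C)CC[C@H]2[C@H](O)[C@@H]1O | target

Total step count: 19. Longest linear sequence: 17 steps (steps 1–14 and 17–19); the side-chain acid 31 is made separately in steps 15–16.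

Steps most likely to fail

Step 8. The process at risk is an insufficient preference for the ester-endo transition state, which would give cis-fused material, or thermal decay of the dienol ether before ring closure. The fallback sets out from 17 and raises the dienophile reactivity instead of the temperature. The ester is reduced with i-Bu2AlH (CH2Cl2, −78 °C) to the allylic alcohol F1, and MnO2 (CH2Cl2, rt) oxidises this to the (E)-β-methyl enal F2. This much stronger dienophile should cyclise at or slightly above room temperature, where the dienol ether is stable and the endo preference of a formyl group is larger, to give the cycloadduct aldehyde F3. F3 is reduced in the same flask (NaBH4, MeOH, 0 °C) to 19, where the route is rejoined.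

Step 4. The process at risk is poor facial selectivity at C7, or competing 1,2-addition of the Grignard reagent. The fallback sets out from 8 and delivers the isopropenyl group under catalyst control by rhodium-catalysed asymmetric conjugate addition (Hayashi–Miyaura reaction) of CH2=C(CH3)BF3K with Rh(acac)(C2H4)2 and BINAP in dioxane/H2O. The BINAP enantiomer is chosen to direct the alkenyl group to the face that gives 7S and so reinforce the substrate bias; both ligand enantiomers would be tested. The product is 11 itself, so the route is rejoined at 11 and no new compound arises (F0).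

Step 2. The process at risk is base-induced β-elimination of the C9 oxygen from the open-chain aldehyde, or slow olefination of the lactol by the less reactive acetal-bearing ylide. The fallback sets out from 3: methylenation with the more reactive ylide from Ph3PCH3Br and KOtBu (THF) gives [(4R,5S)-5-allyl-2,2-dimethyl-1,3-dioxolan-4-yl]methanol F4. Cross-metathesis of its terminal alkene with 2-vinyl-1,3-dioxolane (second-generation Hoveyda–Grubbs catalyst, CH2Cl2, 40 °C) then gives 5, mainly as the E isomer, where the route is rejoined.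

Further compounds
F1 | step 8 | (2E,5S)-5-[(4R,5S)-5-[(1E,3E)-4-(tert-butyldimethylsilyloxy)buta-1,3-dien-1-yl]-2,2-dimethyl-1,3-dioxolan-4-yl]-3,6-dimethylhepta-2,6-dien-1-ol | OC/C=C(\C)C[C@@H](C(C)=C)[C@H]1OC(C)(C)O[C@H]1/C=C/C=C/O[Si](C)(C)C(C)(C)C
F2 | step 8 | (2E,5S)-5-[(4R,5S)-5-[(1E,3E)-4-(tert-butyldimethylsilyloxy)buta-1,3-dien-1-yl]-2,2-dimethyl-1,3-dioxolan-4-yl]-3,6-dimethylhepta-2,6-dienal | O=C/C=C(\C)C[C@@H](C(C)=C)[C@H]1OC(C)(C)O[C@H]1/C=C/C=C/O[Si](C)(C)C(C)(C)C
F3 | step 8 | 3β-(tert-butyldimethylsilyloxy)-8α,9α-isopropylidenedioxy-10αH-eremophila-1,11-dien-15-al | C=C(C)[C@@H]1C[C@]2(C)[C@@H](C=O)[C@@H](O[Si](C)(C)C(C)(C)C)C=C[C@H]2[C@H](OC(C)(C)O3)[C@@H]13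
F0 | step 4 | none | none
F4 | step 2 | [(4R,5S)-5-allyl-2,2-dimethyl-1,3-dioxolan-4-yl]methanol | OC[C@H]1OC(C)(C)O[C@H]1CC=C
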